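At 6.00 min, the last reading of Sunday's flask, I asked how fast the starting complex was still falling, since this same flask is asked about at 20 min.

all flasks: starting complex 0.050 M
- Sunday's: incoming ligand 0.050 M; the very flask that is asked about, followed so far
- flask: incoming ligand 0.0500 M; time 20 min

- Sunday's (time / min: complex with one exchanged / %, complex with two exchanged / %, starting complex / %): 1.00: 66.0, 1.3, 31.5; 2.00: 75.4, 3.1, 20.7; 3.00: 78.1, 4.1, 16.9; 4.00: 80.1, 3.7, 15.2; 5.00: 80.0, 5.3, 14.6; 6.00: 81.4, 5.1, 14.5

(standard deviation of a reading: 0.5 percentage points)

1. equivalents of incoming ligand to starting complex, everything else as given, that leave most complex with one exchanged at 20 min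
2. the amount of complex with one exchanged then, in percent of the starting complex charged
3. the amount of complex with one exchanged with the amounts as given



Counting one incoming ligand in each complex with one exchanged and two in each complex with two exchanged, that reading puts 91.6 % of the charged ligand on complexes. This is one ligand molecule's chance of ending on a complex, which I call the capture share, f.

I took the rate as k times starting complex times incoming ligand, whose charges are equal. The first minute then reads k = 43.5 M⁻¹ min⁻¹, so the flask began by losing 2.17 min⁻¹ of its charge each minute. The fall of the starting complex slows this by a factor of 6.90. If the uncaptured ligand were still free, it would slow it by a further 11.9, leaving 0.0265 min⁻¹. But the readings from 4.00 min to 6.00 min show 0.00350 min⁻¹, which is slower than that. So I took the uncaptured ligand as lost elsewhere and the flask as standing still, and I expected about 81.4 % complex with one exchanged at 20 min.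

The forecast judged otherwise, that “Irreversible kinetics would not stall like that”. It gave 74.5 % (70 % to 78 %), lower than my figure, and 75 % at 1.03 equiv.

The flask gives 82.4 %, and its best is 86.8 % at 1.18 equiv. Incoming ligand, the limiting reagent, stood at 0 % of its charge at 20.0 min.

    starting complex + incoming ligand → leaving ligand + complex with one exchanged (k = 51.0 M⁻¹ min⁻¹)
    complex with one exchanged + incoming ligand → leaving ligand + complex with two exchanged (k = 2.20 M⁻¹ min⁻¹)
    2 incoming ligand → homo dimer (k = 2.70 M⁻¹ min⁻¹)

Taking f of the ligand and subtracting the 9.98 % held by complex with two exchanged leaves 81.6 %, close to the computed amount. In the neighbour flask charged with 0.030 M of incoming ligand, the same f puts ligand equal to 55.0 % of the starting complex charged on complexes. The computed neighbour flask holds 55.4 % complex with one exchanged and 1.14 % complex with two exchanged, which counts 57.7 %, so its capture share is 96.2 %, higher than f, and f did not carry over unchanged to this charge.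

The numbers in the tables come from a simulation from invented constants.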